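**Plan**

- Retrosynthetic cuts, in order: the C7–CH2 bond of the allyl group (aromatic Claisen from a 6-O-allyl ether), the C2–aryl bond (decarboxylative arylation of a C2 carboxylic acid), the furan O1–C2 bond (ring contraction of a 3-chlorocoumarin), and the pyranone C4–C4a and lactone C–O bonds (Pechmann).
- Enabling feature: in the furan ring, O1, C2, C3 (with its methyl) and C3a map onto O1, C3 (bearing Cl), C4 (with its methyl) and C4a of a 3-chloro-4-methylcoumarin. The lactone carbonyl becomes a carboxyl group on C2, which is later exchanged for the trimethoxyphenyl ring.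
- Forward order: ring A is bought with its three oxygens; the pyranone is fused on by Pechmann condensation; O7 is benzylated and O6 methylated; the pyranone is contracted to the furan; the aryl ring is joined at C2 with loss of CO2.
- The allyl chain is joined last (debenzylation, O-allylation, Claisen shift to C7, the only free ortho position). The terminal alkene therefore never meets a palladium/aryl halide system, and the last step releases the free phenol.
- Stereochemistry: the target has no stereocentre and no stereogenic double bond, so nothing has to be set or protected.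

Key step: step 4

Remark on the chemistry: the target is achiral, so it is a single species by constitution alone. Coumarin numbering is used up to compound 6 and benzofuran numbering from compound 8 on (coumarin C6, C7, C8 become benzofuran C5, C6, C7).

**Step 1**
Reactants: 1 1,2,4-triacetoxybenzene; 2 ethyl 2-chloroacetoacetate
Product: 4 3-chloro-6,7-dihydroxy-4-methylcoumarin, via hydroxyhydroquinone 3 (not isolated)
Conditions: 75% aq H2SO4, 80 °C; then ice-water
Reagents that add atoms: none
Why: Pechmann condensation, in which the acid first hydrolyses the three acetates to triol 3 and then joins its most activated unhindered carbon (para to one hydroxyl, ortho to another) to the ketone of 2 with lactonisation and dehydration, exactly as in the standard preparation of 4-methylesculetin from the same triacetate, the 2-chloro substituent of the keto ester ending up on C3.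

**Step 2**
Reactants: 4 3-chloro-6,7-dihydroxy-4-methylcoumarin
Product: 5 7-benzyloxy-3-chloro-6-hydroxy-4-methylcoumarin
Conditions: BnBr (1.05 equiv), NaHCO3, DMF, 40 °C
Reagents that add atoms: benzyl bromide, BrCc1ccccc1
Why: Regioselective Williamson etherification, since the 7-hydroxyl is para to the C4=C3–C2=O vinylogous ester and therefore much more acidic than the 6-hydroxyl, so hydrogencarbonate should ionise and benzylate only O7, as in the 7-O-selective alkylation of esculetins and the 4-O-selective alkylation of 3,4-dihydroxybenzaldehyde.

**Step 3**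
Reactants: 5 7-benzyloxy-3-chloro-6-hydroxy-4-methylcoumarin
Product: 6 7-benzyloxy-3-chloro-6-methoxy-4-methylcoumarin
Conditions: MeI, K2CO3, acetone, reflux
Reagents that add atoms: iodomethane, CI
Why: Williamson methylation of the one remaining phenol, under anhydrous carbonate conditions that leave the lactone and the vinylic chloride untouched.

**Step 4**
Reactants: 6 7-benzyloxy-3-chloro-6-methoxy-4-methylcoumarin
Product: 8 6-benzyloxy-5-methoxy-3-methylbenzofuran-2-carboxylic acid, via ring-opened chlorobutenoate dianion 7 (not isolated)
Conditions: NaOH (10% aq, excess), EtOH, reflux; then aq HCl, 0 °C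
Reagents that add atoms: sodium hydroxide, [Na+].[OH-]
Why: Hydroxide should open the lactone of 6 to the dianion 7, whose freed phenoxide (the former O1 on C8a) attacks the chlorine-bearing vinylic carbon by intramolecular addition–elimination with loss of chloride, which forms the O1–C2 bond of the furan and leaves the former lactone carbon as the carboxylate on C2. The closest known reaction is the Perkin coumarin-to-benzofuran rearrangement of 3-halocoumarins, which is established for 3-halo-4-methylcoumarins including 7-oxygenated ones. The furan closes in a 5-endo-trig mode at the vinylic carbon, which is accepted for this vinylic substitution because the ring formed is aromatic. No stereocentre is created. The selectivity needed is cyclisation of 7 rather than simple relactonisation on acidification or intermolecular attack by hydroxide, and it is secured by prolonged heating with excess base before the acid quench, by the five-membered intramolecular path, and by the benzyl and methyl ethers, which are inert to hydroxide and leave the reacting oxygen as the only phenoxide.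

**Step 5**
Reactants: 8 6-benzyloxy-5-methoxy-3-methylbenzofuran-2-carboxylic acid; 9 5-bromo-1,2,3-trimethoxybenzene
Product: 10 6-benzyloxy-5-methoxy-3-methyl-2-(3,4,5-trimethoxyphenyl)benzofuran
Conditions: Pd[P(t-Bu)3]2 (5 mol %), Cs2CO3 (1.5 equiv), n-Bu4NCl (1 equiv), DMF, 170 °C (microwave or sealed tube)
Reagents that add atoms: none
Why: Palladium-catalysed decarboxylative cross-coupling of a heteroaryl 2-carboxylic acid with an aryl bromide, in which the arylpalladium(II) bromide palladates the electron-rich caesium carboxylate at C2, CO2 is lost and reductive elimination forms the C2–aryl bond, a process known for 3-methylbenzofuran-2-carboxylic acid, where the C3 methyl blocks competing C3 arylation, and run here on a substrate with no alkene or free phenol.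

**Step 6**
Reactants: 10 6-benzyloxy-5-methoxy-3-methyl-2-(3,4,5-trimethoxyphenyl)benzofuran
Product: 11 6-hydroxy-5-methoxy-3-methyl-2-(3,4,5-trimethoxyphenyl)benzofuran
Conditions: H2 (1 atm), 10% Pd/C, EtOAc–MeOH, rt
Reagents that add atoms: none
Why: Catalytic hydrogenolysis of the benzyl ether, which at ambient pressure and temperature should not reduce the tetrasubstituted, aryl-conjugated furan double bond or the methyl ethers.

**Step 7**
Reactants: 11 6-hydroxy-5-methoxy-3-methyl-2-(3,4,5-trimethoxyphenyl)benzofuran; 12 allyl bromide
Product: 13 6-allyloxy-5-methoxy-3-methyl-2-(3,4,5-trimethoxyphenyl)benzofuran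
Conditions: K2CO3, acetone, reflux
Reagents that add atoms: none
Why: Williamson O-allylation (SN2) of the single phenol with a reactive allylic bromide.

**Step 8**
Reactants: 13 6-allyloxy-5-methoxy-3-methyl-2-(3,4,5-trimethoxyphenyl)benzofuran
Product: 15 7-allyl-6-hydroxy-5-methoxy-3-methyl-2-(3,4,5-trimethoxyphenyl)benzofuran, via ortho-dienone 14 (not isolated)
Conditions: N,N-diethylaniline, 200 °C, Ar; dilute HCl wash
Reagents that add atoms: none
Why: Aromatic Claisen rearrangement, a [3,3]-sigmatropic shift of the allyl group from O6 to C7, the only ortho carbon able to rearomatise because C5 carries the methoxy group, followed by enolisation of dienone 14 to the phenol, as known for 7-allyloxycoumarins and 6-allyloxybenzofurans.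

**Compound list**

1 | 1,2,4-triacetoxybenzene | CC(=O)Oc1ccc(OC(C)=O)c(OC(C)=O)c1 | starting material
2 | ethyl 2-chloroacetoacetate (racemic, configurationally labile) | CCOC(=O)C(Cl)C(C)=O | starting material
3 | hydroxyhydroquinone (benzene-1,2,4-triol) | Oc1ccc(O)c(O)c1 | intermediate (not isolated)
4 | 3-chloro-6,7-dihydroxy-4-methylcoumarin | Cc1c(Cl)c(=O)oc2cc(O)c(O)cc12 | intermediate
5 | 7-benzyloxy-3-chloro-6-hydroxy-4-methylcoumarin | Cc1c(Cl)c(=O)oc2cc(OCc3ccccc3)c(O)cc12 | intermediate
6 | 7-benzyloxy-3-chloro-6-methoxy-4-methylcoumarin | Cc1c(Cl)c(=O)oc2cc(OCc3ccccc3)c(OC)cc12 | intermediate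
7 | ring-opened chlorobutenoate dianion: disodium (E)-3-(4-benzyloxy-5-methoxy-2-oxidophenyl)-2-chlorobut-2-enoate | C/C(=C(\Cl)C(=O)[O-])c1cc(OC)c(OCc2ccccc2)cc1[O-].[Na+].[Na+] | intermediate (not isolated)
8 | 6-benzyloxy-5-methoxy-3-methylbenzofuran-2-carboxylic acid | Cc1c(C(=O)O)oc2cc(OCc3ccccc3)c(OC)cc12 | intermediate
9 | 5-bromo-1,2,3-trimethoxybenzene | COc1cc(Br)cc(OC)c1OC | starting material
10 | 6-benzyloxy-5-methoxy-3-methyl-2-(3,4,5-trimethoxyphenyl)benzofuran | Cc1c(-c2cc(OC)c(OC)c(OC)c2)oc2cc(OCc3ccccc3)c(OC)cc12 | intermediate
11 | 6-hydroxy-5-methoxy-3-methyl-2-(3,4,5-trimethoxyphenyl)benzofuran | Cc1c(-c2cc(OC)c(OC)c(OC)c2)oc2cc(O)c(OC)cc12 | intermediate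
12 | allyl bromide | C=CCBr | starting material
13 | 6-allyloxy-5-methoxy-3-methyl-2-(3,4,5-trimethoxyphenyl)benzofuran | C=CCOc1cc2oc(-c3cc(OC)c(OC)c(OC)c3)c(C)c2cc1OC | intermediate
14 | ortho-dienone: 7-allyl-5-methoxy-3-methyl-2-(3,4,5-trimethoxyphenyl)benzofuran-6(7H)-one (racemic, transient) | C=CCC1C(=O)C(OC)=CC2=C1OC(c1cc(OC)c(OC)c(OC)c1)=C2C | intermediate (not isolated)
15 | 7-allyl-6-hydroxy-5-methoxy-3-methyl-2-(3,4,5-trimethoxyphenyl)benzofuran (CNP0110777.0) | C=CCc1c(O)c(OC)cc2c(C)c(-c3cc(OC)c(OC)c(OC)c3)oc12 | target

**Step count**

Total steps: 8. Longest linear sequence: 8 steps (1 to 15); 9 and 12 are bought and enter at steps 5 and 7.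

**Steps most likely to fail**

Step 5 (decarboxylative arylation). Loss of CO2 followed by protonation at C2 may outrun aryl transfer, or the aryl bromide may be used up by reduction or homocoupling. Fallback: starting from acid 8, the carboxyl group is removed on purpose by copper-mediated protodecarboxylation (Cu2O, 1,10-phenanthroline, NMP–quinoline, 170 °C) to give 6-benzyloxy-5-methoxy-3-methylbenzofuran F1. Its only free furan position, C2, is then arylated with 9 by palladium-catalysed direct C–H arylation (Pd(OAc)2, PCy3·HBF4, pivalic acid, K2CO3, DMA, 100 °C), a concerted metalation–deprotonation process known for benzofurans. This returns to the route at 10.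

Step 2 (site-selective benzylation). Alkylation may spread to the 6-hydroxyl or to both hydroxyls when proton exchange between the two phenoxides is faster than benzylation. Fallback: starting from diol 4, both hydroxyls are acetylated (Ac2O, pyridine) to 6,7-diacetoxy-3-chloro-4-methylcoumarin F2. The more labile 7-acetate, para to the vinylogous carbonyl, is then replaced by benzyl in a deacetylative benzylation (BnBr, K2CO3, KI, acetone, reflux), the method used for 7-O-benzylation of polyacetoxy flavonoids, to give 6-acetoxy-7-benzyloxy-3-chloro-4-methylcoumarin F3. Mild methanolysis of the remaining aryl acetate (catalytic K2CO3 or NH4OAc, MeOH, rt) returns to the route at 5.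

Step 8 (Claisen rearrangement). At the temperature the sigmatropic shift needs, the electron-rich phenol may decompose, or the freshly formed phenol may add to its own allyl double bond. Fallback: starting from phenol 11, the oxygen is capped (MOMCl, i-Pr2NEt, CH2Cl2) as 5-methoxy-6-(methoxymethoxy)-3-methyl-2-(3,4,5-trimethoxyphenyl)benzofuran F4. Directed ortho-metalation (n-BuLi, TMEDA, THF, −78 to 0 °C) should remove the C7 proton, which lies between the MOM ether and the ring oxygen, giving the 7-lithio derivative F5 (not isolated). This is allylated with 12 (catalytic CuI) to 7-allyl-5-methoxy-6-(methoxymethoxy)-3-methyl-2-(3,4,5-trimethoxyphenyl)benzofuran F6. HCl in methanol then removes the MOM group and returns to the route at 15.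

**Further compounds**

F1 | step 5 | 6-benzyloxy-5-methoxy-3-methylbenzofuran | Cc1coc2cc(OCc3ccccc3)c(OC)cc12
F2 | step 2 | 6,7-diacetoxy-3-chloro-4-methylcoumarin | Cc1c(Cl)c(=O)oc2cc(OC(C)=O)c(OC(C)=O)cc12
F3 | step 2 | 6-acetoxy-7-benzyloxy-3-chloro-4-methylcoumarin | Cc1c(Cl)c(=O)oc2cc(OCc3ccccc3)c(OC(C)=O)cc12
F4 | step 8 | 5-methoxy-6-(methoxymethoxy)-3-methyl-2-(3,4,5-trimethoxyphenyl)benzofuran | COCOc1cc2oc(-c3cc(OC)c(OC)c(OC)c3)c(C)c2cc1OC
F5 | step 8 | 7-lithio-5-methoxy-6-(methoxymethoxy)-3-methyl-2-(3,4,5-trimethoxyphenyl)benzofuran | [Li]c1c(OCOC)c(OC)cc2c(C)c(-c3cc(OC)c(OC)c(OC)c3)oc12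
F6 | step 8 | 7-allyl-5-methoxy-6-(methoxymethoxy)-3-methyl-2-(3,4,5-trimethoxyphenyl)benzofuran | C=CCc1c(OCOC)c(OC)cc2c(C)c(-c3cc(OC)c(OC)c(OC)c3)oc12
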